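The numbers in the tables come from a simulation with constants of no real substance, noise included.

The amount of target, counted in percent of the starting material charged, does not grow with the charge: at 8.00 h alder reads 15.1 %, birch with more starting material 13.8 %, and elm with more capture agent 13.9 %, with a scatter of 0.5 percentage points. So I reckon with first-order steps. But alder goes from 4.6 % at 4.00 h to 15.1 % at 8.00 h, which is faster than a straight line, so the runs show an induction period: something stands between starting material and target.

| flask | starting material | capture agent | remark | time |
|---|---|---|---|---|
| maple | 0.016 M | 0.016 M | run made earlier |  |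
| alder | 0.022 M | 0.016 M | run made earlier |  |
| birch | 0.035 M | 0.016 M | run made earlier |  |
| elm | 0.016 M | 0.024 M | run made earlier |  |
| teal | 0.016 M | 0.0160 M | a single well-mixed tank run continuously and read at steady state, 100 h in it on average |  |
| violet | 0.016 M (fed, over 8.00 h) | 0.0160 M | all but starting material at the start; starting material goes in evenly over 8.00 h, the run ends at 10 h | 10 h |
| blue | 0.016 M | 0.0160 M | a single well-mixed tank run continuously and read at steady state, 10 h in it on average |  |
| amber | 0.016 M | 0.0160 M | a closed flask charged with all of it at once and left for 10 h | 10 h |

| run | time / h | target / % |
|---|---|---|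
| maple | 0.833 | 0 |
| maple | 2.00 | 1.9 |
| maple | 4.00 | 4.4 |
| maple | 6.00 | 8.3 |
| alder | 2.00 | 1.8 |
| alder | 4.00 | 4.6 |
| alder | 6.00 | 9.1 |
| alder | 8.00 | 15.1 |
| birch | 0.667 | 1.2 |
| birch | 1.33 | 0.1 |
| birch | 3.00 | 2.7 |
| birch | 8.00 | 13.8 |
| elm | 1.00 | 1.2 |
| elm | 3.00 | 3.1 |
| elm | 5.00 | 6.9 |
| elm | 8.00 | 13.9 |

(standard deviation of a reading: 0.5 percentage points)

- the stated concentrations are those of everything mixed, before any reaction; amounts are the same in each set-up
- the feed brings no volume worth counting
- the earlier runs were made in a closed, stirred flask

- the set-up with the highest amount of target at the outlet or at the end, in percent of the starting material put in ("none" if the first two lie within 2 percentage points) (teal / violet / blue / amber / none)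
- amount of target at the outlet or at the end, in percent of the starting material put in, teal
- amount of target at the outlet or at the end, in percent of the starting material put in, violet
- amount of target at the outlet or at the end, in percent of the starting material put in, blue
- amount of target at the outlet or at the end, in percent of the starting material put in, amber

I take two equal first-order steps in series, so early on the target fraction is y = 0.5(t/τ)^2. Here τ is the chain time, the mean time of one step of that chain. The last reading of each run gives 14.9 h.

Now I set the times of the flasks against τ, from the shortest up. Violet's feed takes 8.00 h, so at reading its starting material has ages from 2.00 h to 10 h, and the law averaged over those ages gives 9.29 %. Next comes amber's 10 h, later than the last readings at 8.00 h; at 0.671 chain times t is no longer small against τ, so the early law is here a rough extrapolation of mine, and it gives 22.5 %. Blue's average stay equals amber's time, but a tank mixes short and long stays, so for a mean stay θ I use the chain's tank form y = (θ/(θ+τ))^2, which gives 16.1 %. Teal's 100 h is 6.71 chain times and gives 75.7 %, my highest.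

The forecast names teal, with teal 85 %, violet 9.5 %, blue 32 % and amber 22 %, noting that “The tanks hold product”; on teal and blue it stands above my figures.

The flasks give teal 49.8 %, violet 9.56 %, blue 16.7 % and amber 18.9 %, so teal is highest.

    starting material → intermediate A (k = 0.120 h⁻¹)
    intermediate B → target (k = 0.00380 h⁻¹)
    capture agent + intermediate B → trapped intermediate (k = 9.30 M⁻¹ h⁻¹)
    intermediate A → target (k = 0.0910 h⁻¹)
    intermediate A ⇌ intermediate B (K = 0.450, k = 0.820 h⁻¹)
    intermediate B → decomposed reagent (k = 0.0460 h⁻¹)

My teal figure stands 26 points above the flask. Violet has not come to rest: at 10.0 h, 0.671 chain times, 50.6 % of its starting material remains. Amber, at the same 0.671 chain times, still holds 30.1 %, and at 100 h its target stands at 57.0 %. Ten times the time is 6.71 chain times for violet: starting material falls to 0 % and target rises by 47 points to 57.0 %. Capture agent falls from 94.6 % to 68.6 % of its own charge, and trapped intermediate reaches 31.4 %.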